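Readings and results are simulated for substances that don't exist.

The summer run and the autumn run were my starting point, and I had to say which of two new flasks would make more product.

common to all: substrate 0.17 M
- autumn: reagent 1.2 equiv; free catalyst 3.5 mol%; temperature 105 °C; run made earlier
- summer: reagent 1.2 equiv; free catalyst 7.8 mol%; temperature 120 °C; run made earlier
- Wednesday's: reagent 1.20 equiv; free catalyst 5.2 mol%; temperature 130 °C; time 40 min
- Thursday's: reagent 1.20 equiv; free catalyst 5.2 mol%; temperature 110 °C; time 40 min

- autumn (time / min: product / %, substrate / %): 6.00: 3, 100; 15.0: 1, 98; 20.0: 1, 98; 40.0: 3, 94; 80.0: 8, 86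
- summer (time / min: product / %, substrate / %): 3.00: 3, 95; 6.00: 6, 96; 10.0: 5, 88; 20.0: 10, 85; 40.0: 24, 70

(scatter of a reading: 1.5 percentage points)

- percentages count the substrate that a species holds: one resting dimer counts as two
- what was read earlier has a scatter of 1.5 percentage points, one standard deviation
- candidate steps: catalyst intermediate E -> free catalyst + product; catalyst intermediate D <-> by-product + catalyst intermediate E; catalyst intermediate A -> catalyst intermediate B; 2 catalyst intermediate C <-> resting dimer; reagent + free catalyst -> catalyst intermediate A; substrate + catalyst intermediate B -> catalyst intermediate C; catalyst intermediate C <-> catalyst intermediate D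

1. the flask that comes out highest in amount of product, in percent of the substrate charged, or "all alike" when all lie within 1.5 percentage points (Wednesday's / Thursday's / all alike)
2. product at the end, in percent of the substrate charged, Wednesday's
3. product at the end, in percent of the substrate charged, Thursday's

I looked for something nearly constant and froze it. I took the turnover frequency: product made per minute per catalyst charged, between the last two readings of a run. Autumn's gave 0.0357 min⁻¹ and summer's gave 0.0897 min⁻¹. I called their ratio, 2.51, the heat factor: what the step from autumn's temperature to summer's multiplies the turnover frequency by. It is a reading, so it carries the scatter of the readings behind it.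

Wednesday's stands as far above summer's temperature as Thursday's stands below it. Scaling by the matching fraction of a step gave 0.166 min⁻¹ for Wednesday's and 0.0486 min⁻¹ for Thursday's. Multiplied by loading and time, these gave 34.5% and 10.1%. I committed to those.

The weak link was the loading, since I had assumed rate proportional to catalyst. So I supposed the other limit, with the catalyst held back in a resting dimer and the rate in the square root of the loading. Reforged that way, the factor became 3.75. Thursday's stayed near 9.47%, but Wednesday's rose to 55.2%, more than my first figure. So my first Wednesday figure became the low end of a span.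

The forecast chose Wednesday's, at 33% (range 24% to 45%), with “negligible lag and some substrate depletion”. For Thursday's it gave 7.5% (range 5% to 11%), less than my figure.

Wednesday's gave 41.1%, more than the forecast, and Thursday's gave 8.83%, so Wednesday's came out highest.

    catalyst intermediate E → free catalyst + product (k = 18.0 min⁻¹, Ea = 102 kJ mol⁻¹)
    catalyst intermediate D ⇌ by-product + catalyst intermediate E (K = 0.0940 M, k = 4.50 min⁻¹, Ea = 106 kJ mol⁻¹, ΔH = 0 kJ mol⁻¹)
    catalyst intermediate A → catalyst intermediate B (k = 19.0 min⁻¹, Ea = 103 kJ mol⁻¹)
    2 catalyst intermediate C ⇌ resting dimer, settled at all times (K = 4700 L mol⁻¹, ΔH = −40.0 kJ mol⁻¹)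
    reagent + free catalyst → catalyst intermediate A (k = 2.60 L mol⁻¹ min⁻¹, Ea = 84.0 kJ mol⁻¹)
    substrate + catalyst intermediate B → catalyst intermediate C (k = 0.930 L mol⁻¹ min⁻¹, Ea = 78.0 kJ mol⁻¹)
    catalyst intermediate C ⇌ catalyst intermediate D (K = 1.60, k = 0.690 min⁻¹, Ea = 94.0 kJ mol⁻¹, ΔH = −39.0 kJ mol⁻¹)
    (constants at 110 °C)

Taken from Thursday's temperature to Wednesday's, the heat factor gave 3.42, but the two flasks differed by 4.65. The resting dimer held 47.4% of Thursday's catalyst at the asked time and 21.3% of Wednesday's. As one part of the account, in runs of this length, taking it away raised Thursday's to 17.6% and Wednesday's to 53.1%, so their ratio fell to 3.02. With the same heat factor, I reckoned a neighbour flask, with Wednesday's amounts and time at 115 °C, at 13.7%, and it gave 13.7%.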